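## Strategy

- **Bonds cut:** the ester is cut at its O–CH2 bond into a primary alcohol and (Z)-2-(silyloxymethyl)but-2-enoic acid. The CH2O carbon is traced back to an amide carbonyl, the benzylic C–H of the carbinol to a ketone reduction, and the bond from the branching carbon to the allylic CH2 to a Pd-allylation.
- **Enabling feature:** apart from its two dimethoxybenzene rings the target is acyclic, and its only stereocentres are the benzylic carbinol carbon and the adjacent carbon carrying the CH2O–acyl arm. With the CH2O carbon carried as a morpholine amide C=O and the carbinol as the aryl ketone, that adjacent carbon lies between two carbonyls and epimerises, so one reduction of a racemate can set both centres.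
- **Forward order:** aroyl Meldrum's acid to β-keto morpholine amide; the chain is joined at the α-carbon by Tsuji–Trost allylation with a 1-arylallyl carbonate; dynamic kinetic transfer hydrogenation; silylation and amide reduction; the chain is joined last at the ester oxygen; desilylation. No ring is formed.
- **Stereochemistry:** the (S)-carbinol comes from the (S,S)-Ru/TsDPEN catalyst and the adjacent centre from the syn-selective dynamic kinetic resolution. The E-styrene comes from attack at the unsubstituted terminus of the π-allyl complex. The Z-enoate comes from (Z)-2-iodobut-2-enal by retentive iodine–lithium exchange and carboxylation, and is kept because the acid is coupled as a nucleophile.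

Key step: step 5

Remark (assumption on the chemistry): the (S,S)-catalyst is assigned to the (S)-carbinol by analogy with aryl alkyl ketone reductions. Should the sense of induction prove opposite, the (R,R)-complex would be used with no other change.

## Route

Step 1
Reactants: 1 3,4-dimethoxybenzoyl chloride; 2 2,2-dimethyl-1,3-dioxane-4,6-dione (Meldrum's acid)
Product: 3 5-[(3,4-dimethoxyphenyl)(hydroxy)methylidene]-2,2-dimethyl-1,3-dioxane-4,6-dione
Conditions: pyridine (2.2 equiv), DMAP (cat.), CH2Cl2, 0 °C → rt; 1 M HCl wash; used crude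
Reagents that add atoms: none
Why: C-acylation of the strongly C–H acidic Meldrum's acid by an aroyl chloride (Oikawa–Yonemitsu-type acylation) should give the enolised acyl Meldrum's acid, which survives the acidic wash.

Step 2
Reactants: 3 5-[(3,4-dimethoxyphenyl)(hydroxy)methylidene]-2,2-dimethyl-1,3-dioxane-4,6-dione; 4 morpholine
Product: 5 1-(3,4-dimethoxyphenyl)-3-(morpholin-4-yl)propane-1,3-dione
Conditions: morpholine (1.05 equiv), toluene, 90 °C
Reagents that add atoms: none
Why: Thermal aminolysis of an acyl Meldrum's acid (decarboxylative acyl transfer with loss of acetone and CO2) is the standard route to β-keto amides, and one equivalent of amine avoids enaminone formation.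

Step 3
Reactants: 6 3,4-dimethoxybenzaldehyde; 7 vinylmagnesium bromide
Product: 9 racemic 1-(3,4-dimethoxyphenyl)prop-2-en-1-yl methyl carbonate, via magnesium allylic alkoxide 8 (not isolated)
Conditions: THF, −78 → 0 °C; then ClCO2Me, 0 °C → rt; filtration through Et3N-deactivated silica
Reagents that add atoms: methyl chloroformate, COC(=O)Cl
Why: Grignard 1,2-addition to the non-enolisable aldehyde followed by O-acylation of the alkoxide in the same flask (carbonate formation) should give the carbonate; its stereocentre is left racemic because it is erased in the π-allyl complex of step 4.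

Step 4
Reactants: 5 1-(3,4-dimethoxyphenyl)-3-(morpholin-4-yl)propane-1,3-dione; 9 racemic 1-(3,4-dimethoxyphenyl)prop-2-en-1-yl methyl carbonate
Product: 10 racemic 2-[(E)-3-(3,4-dimethoxyphenyl)prop-2-en-1-yl]-1-(3,4-dimethoxyphenyl)-3-(morpholin-4-yl)propane-1,3-dione
Conditions: Pd(PPh3)4 (3 mol%), THF, rt → 40 °C; 5 in slight excess (1.3 equiv)
Reagents that add atoms: none
Why: In this Tsuji–Trost allylic alkylation Pd(0) ionises the carbonate to a 1-aryl-π-allyl complex and methoxide (after loss of CO2), the methoxide deprotonates 5, and the soft enolate should attack the unsubstituted allyl terminus to give the conjugated E-styrene, a second allylation being disfavoured at the hindered α-C–H of 10.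

Step 5
Reactants: 10 racemic 2-[(E)-3-(3,4-dimethoxyphenyl)prop-2-en-1-yl]-1-(3,4-dimethoxyphenyl)-3-(morpholin-4-yl)propane-1,3-dione
Product: 11 (2S,3S)-2-[(E)-3-(3,4-dimethoxyphenyl)prop-2-en-1-yl]-3-(3,4-dimethoxyphenyl)-3-hydroxy-1-(morpholin-4-yl)propan-1-one
Conditions: RuCl[(S,S)-TsDPEN](p-cymene) (2 mol%), HCO2H/Et3N (1:1), DMF, 35 °C
Reagents that add atoms: none
Why: Formate converts the 16-electron Ru amido complex into the Ru–H/N–H species, which passes hydride and proton to the aryl ketone through an outer-sphere six-membered transition state, while triethylamine removes and returns the C–H between the ketone and amide carbonyls of 10 so that the two enantiomers interconvert through the enol faster than the slower one is reduced. The closest known reaction type is the Noyori-type asymmetric transfer hydrogenation of racemic α-alkyl β-keto amides under dynamic kinetic resolution, which is syn-selective. No ring is closed. The carbinol centre C3 (S) is set by the catalyst, whose (S,S)-TsDPEN ligand and η6-arene recognise the dimethoxyphenyl group of the ketone as in the reduction of acetophenone to (S)-1-phenylethanol; the centre C2 (S) is set by the substrate, because A(1,3) strain keeps the α-C–H in the plane of the morpholine amide and only in the (2S)-epimer does the arylallyl chain lie anti to the hydride trajectory on the catalyst-preferred face. The step needs enantioface selection at C=O, syn over anti selection between the equilibrating epimers and chemoselection for C=O over C=C; the aryl/alkyl difference at the ketone should secure the first, the doubly activated α-C–H together with the conformational bias of the tertiary amide the second, and the inertness of an unpolarised styrene to bifunctional hydride transfer the third.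

Step 6
Reactants: 11 (2S,3S)-2-[(E)-3-(3,4-dimethoxyphenyl)prop-2-en-1-yl]-3-(3,4-dimethoxyphenyl)-3-hydroxy-1-(morpholin-4-yl)propan-1-one
Product: 12 (2S,3S)-2-[(E)-3-(3,4-dimethoxyphenyl)prop-2-en-1-yl]-3-(3,4-dimethoxyphenyl)-1-(morpholin-4-yl)-3-(triethylsilyloxy)propan-1-one
Conditions: TESCl, imidazole, DMF, 0 °C → rt
Reagents that add atoms: chlorotriethylsilane, CC[Si](Cl)(CC)CC
Why: Silyl ether formation at the secondary benzylic alcohol under imidazole catalysis touches neither stereocentre, keeps the carbinol out of the later Mitsunobu reaction and gives a group that buffered fluoride removes easily.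

Step 7
Reactants: 12 (2S,3S)-2-[(E)-3-(3,4-dimethoxyphenyl)prop-2-en-1-yl]-3-(3,4-dimethoxyphenyl)-1-(morpholin-4-yl)-3-(triethylsilyloxy)propan-1-one
Product: 13 (2R,3S)-2-[(E)-3-(3,4-dimethoxyphenyl)prop-2-en-1-yl]-3-(3,4-dimethoxyphenyl)-3-(triethylsilyloxy)propan-1-ol
Conditions: LiH2N·BH3 (4 equiv, from BH3·NH3 and LDA), THF, 0 °C → rt; then aq NH4Cl
Reagents that add atoms: none
Why: Lithium amidotrihydroborate reduces tertiary amides to primary alcohols (Myers-type amide reduction via hemiaminal collapse and a second hydride transfer); it is only weakly basic, so the α-centre should not epimerise, and the silyl ether and styrene are inert to it (the descriptor at C2 changes to R only because the CIP priorities change).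

Step 8
Reactants: 14 (E)-crotonaldehyde
Product: 15 (Z)-2-iodobut-2-enal
Conditions: I2, K2CO3, DMAP (0.2 equiv), THF/H2O (1:1), rt; used without delay
Reagents that add atoms: iodine, II
Why: Amine-catalysed α-iodination of an enal (Baylis–Hillman-type conjugate addition, iodination of the enolate and E1cB elimination) should give the α-iodoenal with methyl trans to the formyl group, which is the Z isomer.

Step 9
Reactants: 15 (Z)-2-iodobut-2-enal
Product: 16 (Z)-2-iodobut-2-en-1-ol
Conditions: NaBH4, CeCl3·7H2O, MeOH, 0 °C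
Reagents that add atoms: none
Why: Luche reduction is a 1,2-selective hydride addition to the enal that leaves the vinyl iodide and the alkene geometry untouched.

Step 10
Reactants: 16 (Z)-2-iodobut-2-en-1-ol
Product: 17 (Z)-tert-butyl[(2-iodobut-2-en-1-yl)oxy]dimethylsilane
Conditions: TBSCl, imidazole, CH2Cl2, 0 °C → rt
Reagents that add atoms: tert-butylchlorodimethylsilane, CC(C)(C)[Si](C)(C)Cl
Why: Standard silylation of a primary allylic alcohol masks the hydroxyl during the lithiation and the esterification.

Step 11
Reactants: 17 (Z)-tert-butyl[(2-iodobut-2-en-1-yl)oxy]dimethylsilane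
Product: 19 (Z)-2-[(tert-butyldimethylsilyloxy)methyl]but-2-enoic acid, via alkenyllithium 18 (not isolated)
Conditions: t-BuLi (2.1 equiv), Et2O, −78 °C; then CO2 (dry gas), −78 → 0 °C; 1 M HCl to pH 4 at 0 °C
Reagents that add atoms: carbon dioxide, O=C=O
Why: Iodine–lithium exchange at −78 °C gives a configurationally stable alkenyllithium that is carboxylated with retention (halogen–lithium exchange/carboxylation, the classical stereospecific route to angelic-type acids), so the acid is reached without an ester hydrolysis that could cause Z to E isomerisation.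

Step 12
Reactants: 13 (2R,3S)-2-[(E)-3-(3,4-dimethoxyphenyl)prop-2-en-1-yl]-3-(3,4-dimethoxyphenyl)-3-(triethylsilyloxy)propan-1-ol; 19 (Z)-2-[(tert-butyldimethylsilyloxy)methyl]but-2-enoic acid
Product: 20 (2R,3S)-2-[(E)-3-(3,4-dimethoxyphenyl)prop-2-en-1-yl]-3-(3,4-dimethoxyphenyl)-3-(triethylsilyloxy)propyl (Z)-2-[(tert-butyldimethylsilyloxy)methyl]but-2-enoate
Conditions: PPh3, DIAD, THF, 0 °C → rt; 19 (1.2 equiv)
Reagents that add atoms: none
Why: In the Mitsunobu esterification the alcohol is activated as its alkoxyphosphonium ion and displaced by the carboxylate in an SN2 reaction at the primary carbon, so no stereocentre is involved and the acid is never an acyl electrophile, which should preserve the Z geometry.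

Step 13
Reactants: 20 (2R,3S)-2-[(E)-3-(3,4-dimethoxyphenyl)prop-2-en-1-yl]-3-(3,4-dimethoxyphenyl)-3-(triethylsilyloxy)propyl (Z)-2-[(tert-butyldimethylsilyloxy)methyl]but-2-enoate
Product: 21 (2R,3S)-2-[(E)-3-(3,4-dimethoxyphenyl)prop-2-en-1-yl]-3-(3,4-dimethoxyphenyl)-3-hydroxypropyl (Z)-2-(hydroxymethyl)but-2-enoate (CNP0417076.1)
Conditions: HF·pyridine, pyridine, THF, 0 °C → rt
Reagents that add atoms: none
Why: Fluoride-mediated desilylation should cleave the secondary TES and primary TBS ethers, the pyridine buffer keeping the medium too mild for 1,3-acyl migration or ionisation of the electron-rich benzylic alcohol.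

## Compound list

1 | 3,4-dimethoxybenzoyl chloride | COc1ccc(C(=O)Cl)cc1OC | starting material
2 | 2,2-dimethyl-1,3-dioxane-4,6-dione (Meldrum's acid) | CC1(C)OC(=O)CC(=O)O1 | starting material
3 | 5-[(3,4-dimethoxyphenyl)(hydroxy)methylidene]-2,2-dimethyl-1,3-dioxane-4,6-dione | COc1ccc(C(O)=C2C(=O)OC(C)(C)OC2=O)cc1OC | intermediate
4 | morpholine | C1COCCN1 | starting material
5 | 1-(3,4-dimethoxyphenyl)-3-(morpholin-4-yl)propane-1,3-dione | COc1ccc(C(=O)CC(=O)N2CCOCC2)cc1OC | intermediate
6 | 3,4-dimethoxybenzaldehyde | COc1ccc(C=O)cc1OC | starting material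
7 | vinylmagnesium bromide | C=C[Mg]Br | starting material
8 | bromomagnesium 1-(3,4-dimethoxyphenyl)prop-2-en-1-olate (racemic, not isolated) | COc1ccc(C(C=C)O[Mg]Br)cc1OC | intermediate
9 | racemic 1-(3,4-dimethoxyphenyl)prop-2-en-1-yl methyl carbonate | COC(=O)OC(C=C)c1ccc(OC)c(OC)c1 | intermediate
10 | racemic 2-[(E)-3-(3,4-dimethoxyphenyl)prop-2-en-1-yl]-1-(3,4-dimethoxyphenyl)-3-(morpholin-4-yl)propane-1,3-dione | COc1ccc(/C=C/CC(C(=O)N2CCOCC2)C(=O)c2ccc(OC)c(OC)c2)cc1OC | intermediate
11 | (2S,3S)-2-[(E)-3-(3,4-dimethoxyphenyl)prop-2-en-1-yl]-3-(3,4-dimethoxyphenyl)-3-hydroxy-1-(morpholin-4-yl)propan-1-one | O=C(N1CCOCC1)[C@@H](C/C=C/c1ccc(OC)c(OC)c1)[C@H](O)c1ccc(OC)c(OC)c1 | intermediate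
12 | (2S,3S)-2-[(E)-3-(3,4-dimethoxyphenyl)prop-2-en-1-yl]-3-(3,4-dimethoxyphenyl)-1-(morpholin-4-yl)-3-(triethylsilyloxy)propan-1-one | O=C(N1CCOCC1)[C@@H](C/C=C/c1ccc(OC)c(OC)c1)[C@H](O[Si](CC)(CC)CC)c1ccc(OC)c(OC)c1 | intermediate
13 | (2R,3S)-2-[(E)-3-(3,4-dimethoxyphenyl)prop-2-en-1-yl]-3-(3,4-dimethoxyphenyl)-3-(triethylsilyloxy)propan-1-ol | OC[C@@H](C/C=C/c1ccc(OC)c(OC)c1)[C@H](O[Si](CC)(CC)CC)c1ccc(OC)c(OC)c1 | intermediate
14 | (E)-crotonaldehyde | C/C=C/C=O | starting material
15 | (Z)-2-iodobut-2-enal | C/C=C(\I)C=O | intermediate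
16 | (Z)-2-iodobut-2-en-1-ol | C/C=C(\I)CO | intermediate
17 | (Z)-tert-butyl[(2-iodobut-2-en-1-yl)oxy]dimethylsilane | C/C=C(\I)CO[Si](C)(C)C(C)(C)C | intermediate
18 | [1-(tert-butyldimethylsilyloxy)but-2-en-2-yl]lithium, methyl cis to lithium (formally E; not isolated) | C/C=C(\[Li])CO[Si](C)(C)C(C)(C)C | intermediate
19 | (Z)-2-[(tert-butyldimethylsilyloxy)methyl]but-2-enoic acid | C/C=C(/CO[Si](C)(C)C(C)(C)C)C(=O)O | intermediate
20 | (2R,3S)-2-[(E)-3-(3,4-dimethoxyphenyl)prop-2-en-1-yl]-3-(3,4-dimethoxyphenyl)-3-(triethylsilyloxy)propyl (Z)-2-[(tert-butyldimethylsilyloxy)methyl]but-2-enoate | C/C=C(/CO[Si](C)(C)C(C)(C)C)C(=O)OC[C@@H](C/C=C/c1ccc(OC)c(OC)c1)[C@H](O[Si](CC)(CC)CC)c1ccc(OC)c(OC)c1 | intermediate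
21 | (2R,3S)-2-[(E)-3-(3,4-dimethoxyphenyl)prop-2-en-1-yl]-3-(3,4-dimethoxyphenyl)-3-hydroxypropyl (Z)-2-(hydroxymethyl)but-2-enoate (CNP0417076.1) | C/C=C(/CO)C(=O)OC[C@@H](C/C=C/c1ccc(OC)c(OC)c1)[C@H](O)c1ccc(OC)c(OC)c1 | target

## Step count and risks

Total step count: 13. Longest linear sequence: 8 steps (steps 1, 2, 4, 5, 6, 7, 12, 13).

**Step 5.** Enolisation of the α-carbon may be too slow relative to hydride transfer, because the tertiary amide holds the α-C–H in its plane; the dynamic resolution would then become a simple kinetic resolution, or syn/anti discrimination may be poor. The fallback is an auxiliary-controlled aldol. It sets out from aldehyde 6 and returns at alcohol 13.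
- Addition of 7 to 6 with an aqueous quench in place of the chloroformate should give 1-(3,4-dimethoxyphenyl)prop-2-en-1-ol F1.
- Johnson–Claisen rearrangement (triethyl orthoacetate, cat. propionic acid, 140 °C) should give ethyl (E)-5-(3,4-dimethoxyphenyl)pent-4-enoate F2, and saponification (E)-5-(3,4-dimethoxyphenyl)pent-4-enoic acid F3.
- Acylation of (S)-4-benzyloxazolidin-2-one through the pivaloyl mixed anhydride (PivCl, Et3N, LiCl) should give (S)-4-benzyl-3-[(E)-5-(3,4-dimethoxyphenyl)pent-4-enoyl]oxazolidin-2-one F4.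
- The Evans syn-aldol reaction of its Z-boron enolate (Bu2BOTf, iPr2NEt, CH2Cl2, −78 → 0 °C) with a second portion of 6 should set both centres through the Zimmerman–Traxler chair under auxiliary control, giving (S)-4-benzyl-3-[(2S,3S)-2-[(E)-3-(3,4-dimethoxyphenyl)prop-2-en-1-yl]-3-(3,4-dimethoxyphenyl)-3-hydroxypropanoyl]oxazolidin-2-one F5.
- Silylation (TESCl, imidazole) should give the triethylsilyl ether of that aldol adduct F6, and LiBH4 (THF/MeOH, 0 °C) should remove the auxiliary reductively to give 13.

**Step 7.** The triethylsilyl group may migrate from the secondary to the newly formed primary oxygen, or be lost, under the basic reducing conditions. The fallback dispenses with the carbinol protecting group and relies on chemoselective esterification. It sets out from hydroxy amide 11 and returns at target 21.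
- 11 is reduced unprotected with the same amidoborane to (1S,2R)-2-[(E)-3-(3,4-dimethoxyphenyl)prop-2-en-1-yl]-1-(3,4-dimethoxyphenyl)propane-1,3-diol F7.
- Mitsunobu esterification with acid 19 (1 equiv PPh3/DIAD, 0 °C) should take place at the primary hydroxyl only, giving (2R,3S)-2-[(E)-3-(3,4-dimethoxyphenyl)prop-2-en-1-yl]-3-(3,4-dimethoxyphenyl)-3-hydroxypropyl (Z)-2-[(tert-butyldimethylsilyloxy)methyl]but-2-enoate F8.
- Buffered HF·pyridine should then remove the single TBS group to give 21.

**Step 4.** A second allylation of the activated methylene, or attack at the aryl-bearing allyl terminus, may erode the yield of the linear mono-allylated product. The fallback forms the bond between the α-carbon and the ketone carbon instead, so over-allylation cannot occur. It sets out from morpholine 4 and acid chloride 1 and returns at keto amide 10.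
- 4 is acylated with pent-4-enoyl chloride (Et3N, CH2Cl2) to 4-(pent-4-enoyl)morpholine F9.
- Cross-metathesis with 3,4-dimethoxystyrene (second-generation Grubbs catalyst, CH2Cl2, 40 °C) should give (E)-5-(3,4-dimethoxyphenyl)-1-(morpholin-4-yl)pent-4-en-1-one F10.
- Its lithium enolate (LDA, THF, −78 °C, two equivalents of enolate per acyl chloride) is C-acylated with 1 in a crossed Claisen condensation to give 10.

## Further compounds

F1 | step 5 | 1-(3,4-dimethoxyphenyl)prop-2-en-1-ol (racemic) | C=CC(O)c1ccc(OC)c(OC)c1
F2 | step 5 | ethyl (E)-5-(3,4-dimethoxyphenyl)pent-4-enoate | CCOC(=O)CC/C=C/c1ccc(OC)c(OC)c1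
F3 | step 5 | (E)-5-(3,4-dimethoxyphenyl)pent-4-enoic acid | OC(=O)CC/C=C/c1ccc(OC)c(OC)c1
F4 | step 5 | (S)-4-benzyl-3-[(E)-5-(3,4-dimethoxyphenyl)pent-4-enoyl]oxazolidin-2-one | O=C(CC/C=C/c1ccc(OC)c(OC)c1)N1[C@@H](Cc2ccccc2)COC1=O
F5 | step 5 | (S)-4-benzyl-3-[(2S,3S)-2-[(E)-3-(3,4-dimethoxyphenyl)prop-2-en-1-yl]-3-(3,4-dimethoxyphenyl)-3-hydroxypropanoyl]oxazolidin-2-one | O=C([C@@H](C/C=C/c1ccc(OC)c(OC)c1)[C@H](O)c1ccc(OC)c(OC)c1)N1[C@@H](Cc2ccccc2)COC1=O
F6 | step 5 | (S)-4-benzyl-3-[(2S,3S)-2-[(E)-3-(3,4-dimethoxyphenyl)prop-2-en-1-yl]-3-(3,4-dimethoxyphenyl)-3-(triethylsilyloxy)propanoyl]oxazolidin-2-one | O=C([C@@H](C/C=C/c1ccc(OC)c(OC)c1)[C@H](O[Si](CC)(CC)CC)c1ccc(OC)c(OC)c1)N1[C@@H](Cc2ccccc2)COC1=O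
F7 | step 7 | (1S,2R)-2-[(E)-3-(3,4-dimethoxyphenyl)prop-2-en-1-yl]-1-(3,4-dimethoxyphenyl)propane-1,3-diol | OC[C@@H](C/C=C/c1ccc(OC)c(OC)c1)[C@H](O)c1ccc(OC)c(OC)c1
F8 | step 7 | (2R,3S)-2-[(E)-3-(3,4-dimethoxyphenyl)prop-2-en-1-yl]-3-(3,4-dimethoxyphenyl)-3-hydroxypropyl (Z)-2-[(tert-butyldimethylsilyloxy)methyl]but-2-enoate | C/C=C(/CO[Si](C)(C)C(C)(C)C)C(=O)OC[C@@H](C/C=C/c1ccc(OC)c(OC)c1)[C@H](O)c1ccc(OC)c(OC)c1
F9 | step 4 | 4-(pent-4-enoyl)morpholine | C=CCCC(=O)N1CCOCC1
F10 | step 4 | (E)-5-(3,4-dimethoxyphenyl)-1-(morpholin-4-yl)pent-4-en-1-one | O=C(CC/C=C/c1ccc(OC)c(OC)c1)N1CCOCC1
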